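**Plan**
1. Retrosynthesis: after removal of the protecting groups and two helper groups, the second dihydrofuran ring is cut at O1–C7a and C3–C3a together, the two bonds that join ring A (the formyl-bearing benzo ring) to the O1–C2–C3 unit.
2. Enabling feature: ring A carries O1 and C3 on adjacent carbons C7a and C3a (an aryne retron), and O1–C2–C3 with its two trans aryl groups is a trans-2,3-diaryloxirane; the ring is therefore the formal insertion of an aryne into the C3–O bond of that oxirane.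
3. Helpers: a chlorine at C4 of ring A steers the oxygen to C7a, a triflate on the C2 aryl ring forces the oxirane to open at C3, a dioxolane masks the aldehyde; all three are removed after the key step.
4. Further cuts: oxirane to E-stilbene (Shi epoxidation), stilbene to aldehyde (Horner–Wadsworth–Emmons), aldehyde to aryl bromide; the first dihydrobenzofuran (benzo ring B, its two aryl rings D and E) is cut at C2'–C3' (carbene C–H insertion).
5. Forward order: first dihydrofuran by dirhodium carbene C–H insertion, C2' epimerisation, formylation, olefination, epoxidation, aryne insertion closing the second dihydrofuran on ring A, helper removal, global demethylation.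
6. Stereochemistry: C3' from the chiral dirhodium catalyst, C2' by thermodynamic epimerisation to trans, C2 from the reagent-controlled Shi epoxidation, C3 from retentive, trans-selective ring closure in the key step.

Key step: step 16

Assumption: the sense of induction of Rh2(R-PTAD)4 in step 6 is taken to give the 3R centre of 10; if a model insertion shows the opposite sense, the antipodal catalyst Rh2(S-PTAD)4 is used.

**Step 1**
Reactants: 1 2-bromo-4,6-dimethoxybenzaldehyde
Product: 2 2-bromo-6-hydroxy-4-methoxybenzaldehyde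
Conditions: BCl3 (1.2 equiv), CH2Cl2, −78 °C → rt; aq. work-up
Reagents that add atoms: none
Why: Chelation-controlled Lewis-acid ether cleavage, in which BCl3 bound to the aldehyde oxygen should cleave only the ortho methoxy group and leave the para one.

**Step 2**
Reactants: 2 2-bromo-6-hydroxy-4-methoxybenzaldehyde; 3 4-methoxybenzyl chloride
Product: 4 2-bromo-4-methoxy-6-[(4-methoxyphenyl)methoxy]benzaldehyde
Conditions: K2CO3, NaI (cat.), DMF, 60 °C
Reagents that add atoms: none
Why: Williamson etherification of the phenol, which installs the benzylic CH2 that later becomes C2' together with its 4-methoxyphenyl ring.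

**Step 3**
Reactants: 4 2-bromo-4-methoxy-6-[(4-methoxyphenyl)methoxy]benzaldehyde; 5 3,5-dimethoxyphenylmagnesium chloride (commercial THF solution)
Product: 6 {2-bromo-4-methoxy-6-[(4-methoxyphenyl)methoxy]phenyl}(3,5-dimethoxyphenyl)methanol (racemic)
Conditions: THF, −78 → 0 °C; sat. aq. NH4Cl
Reagents that add atoms: none
Why: Grignard addition to the aldehyde, which is faster than attack on the aryl bromide at low temperature; the new carbinol centre is removed in the next step.

**Step 4**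
Reactants: 6 {2-bromo-4-methoxy-6-[(4-methoxyphenyl)methoxy]phenyl}(3,5-dimethoxyphenyl)methanol
Product: 7 {2-bromo-4-methoxy-6-[(4-methoxyphenyl)methoxy]phenyl}(3,5-dimethoxyphenyl)methanone
Conditions: Dess–Martin periodinane, CH2Cl2, rt
Reagents that add atoms: none
Why: Dess–Martin oxidation of a diaryl carbinol to the benzophenone under conditions that leave the benzyl ether and the electron-rich rings intact.

**Step 5**
Reactants: 7 {2-bromo-4-methoxy-6-[(4-methoxyphenyl)methoxy]phenyl}(3,5-dimethoxyphenyl)methanone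
Product: 8 {2-bromo-4-methoxy-6-[(4-methoxyphenyl)methoxy]phenyl}(3,5-dimethoxyphenyl)methanone hydrazone (E/Z mixture)
Conditions: N2H4·H2O (excess), AcOH (cat.), EtOH, 100 °C (sealed tube)
Reagents that add atoms: hydrazine, NN
Why: Acid-catalysed hydrazone condensation, driven by excess hydrazine and heat because the carbonyl group is flanked by two ortho substituents.

**Step 6**
Reactants: 8 {2-bromo-4-methoxy-6-[(4-methoxyphenyl)methoxy]phenyl}(3,5-dimethoxyphenyl)methanone hydrazone
Product: 10 (2S,3R)-4-bromo-3-(3,5-dimethoxyphenyl)-6-methoxy-2-(4-methoxyphenyl)-2,3-dihydro-1-benzofuran (cis), via diaryldiazomethane 9 (not isolated)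
Conditions: MnO2, CH2Cl2, 0 °C → rt, filtration; filtrate added slowly to Rh2(R-PTAD)4 (1 mol%), CH2Cl2, 0 °C
Reagents that add atoms: none
Why: Oxidation of the hydrazone to the diazo compound and intramolecular 1,5 C–H insertion of the donor/donor dirhodium carbene into the electron-rich 4-methoxybenzylic C–H bond next to oxygen; the concerted insertion should give the cis-2,3-diaryl ring and the chiral carboxylate ligands set the absolute configuration at C3'.

**Step 7**
Reactants: 10 (2S,3R)-4-bromo-3-(3,5-dimethoxyphenyl)-6-methoxy-2-(4-methoxyphenyl)-2,3-dihydro-1-benzofuran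
Product: 11 (2R,3R)-4-bromo-3-(3,5-dimethoxyphenyl)-6-methoxy-2-(4-methoxyphenyl)-2,3-dihydro-1-benzofuran (trans)
Conditions: BF3·OEt2 (20 mol%), CH2Cl2, −20 → 0 °C
Reagents that add atoms: none
Why: Lewis-acid-catalysed epimerisation, in which reversible heterolysis of the C2'–O bond to the 4-methoxybenzylic cation and reclosure should funnel the cis isomer into the more stable trans isomer, inverting C2' while the catalyst-set C3' is untouched.

**Step 8**
Reactants: 11 (2R,3R)-4-bromo-3-(3,5-dimethoxyphenyl)-6-methoxy-2-(4-methoxyphenyl)-2,3-dihydro-1-benzofuran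
Product: 13 (2R,3R)-3-(3,5-dimethoxyphenyl)-6-methoxy-2-(4-methoxyphenyl)-2,3-dihydro-1-benzofuran-4-carbaldehyde, via aryllithium 12 (not isolated)
Conditions: n-BuLi, THF, −78 °C; DMF, −78 → 0 °C; H2O
Reagents that add atoms: N,N-dimethylformamide, CN(C)C=O
Why: Bromine–lithium exchange followed by formylation of the aryllithium with DMF, which is fast at −78 °C and leaves both stereocentres unchanged.

**Step 9**
Reactants: 14 diethyl [(4-hydroxyphenyl)methyl]phosphonate
Product: 15 4-[(diethoxyphosphoryl)methyl]phenyl trifluoromethanesulfonate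
Conditions: Tf2O, pyridine, CH2Cl2, 0 °C
Reagents that add atoms: trifluoromethanesulfonic anhydride, O=S(=O)(OS(=O)(=O)C(F)(F)F)C(F)(F)F
Why: O-Sulfonylation of the phenol, which installs the electron-withdrawing triflate that will later direct the opening of the oxirane.

**Step 10**
Reactants: 13 (2R,3R)-3-(3,5-dimethoxyphenyl)-6-methoxy-2-(4-methoxyphenyl)-2,3-dihydro-1-benzofuran-4-carbaldehyde; 15 4-[(diethoxyphosphoryl)methyl]phenyl trifluoromethanesulfonate
Product: 17 4-[(E)-2-[(2R,3R)-3-(3,5-dimethoxyphenyl)-6-methoxy-2-(4-methoxyphenyl)-2,3-dihydro-1-benzofuran-4-yl]ethenyl]phenyl trifluoromethanesulfonate, via sodium phosphonate carbanion 16 (not isolated)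
Conditions: NaH, THF, 0 °C; then 13, 0 °C → rt
Reagents that add atoms: none
Why: Horner–Wadsworth–Emmons olefination with a benzylic phosphonate, which should give the E-stilbene; the carbanion is preformed with NaH so that no alkoxide is present to attack the triflate.

**Step 11**
Reactants: 17 4-[(E)-2-[(2R,3R)-3-(3,5-dimethoxyphenyl)-6-methoxy-2-(4-methoxyphenyl)-2,3-dihydro-1-benzofuran-4-yl]ethenyl]phenyl trifluoromethanesulfonate
Product: 18 4-[(2S,3S)-3-[(2R,3R)-3-(3,5-dimethoxyphenyl)-6-methoxy-2-(4-methoxyphenyl)-2,3-dihydro-1-benzofuran-4-yl]oxiran-2-yl]phenyl trifluoromethanesulfonate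
Conditions: ent-Shi ketone (L-series, from L-sorbose; 30 mol%), Oxone (2KHSO5·KHSO4·K2SO4), K2CO3, Bu4NHSO4 (cat.), Na2B4O7 buffer, MeCN–CH2(OMe)2–H2O, 0 °C
Reagents that add atoms: potassium peroxymonosulfate (active component of Oxone), [K+].[O-]S(=O)(=O)OO
Why: Shi asymmetric epoxidation of a trans-diaryl alkene by the chiral dioxirane through the spiro transition state; the L-series ketone should deliver oxygen to the face that gives the (2S,3S)-oxirane under reagent control, and the addition is stereospecifically trans.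

**Step 12**
Reactants: 19 2-chloro-3-hydroxybenzaldehyde
Product: 20 2-chloro-3-(1,3-dioxolan-2-yl)phenol
Conditions: ethylene glycol, TsOH·H2O (cat.), toluene, reflux (Dean–Stark)
Reagents that add atoms: ethane-1,2-diol, OCCO
Why: Acid-catalysed acetalisation with azeotropic removal of water, which masks the aldehyde for the organolithium, fluoride, hydroxide and palladium steps.

**Step 13**
Reactants: 20 2-chloro-3-(1,3-dioxolan-2-yl)phenol
Product: 21 2-chloro-3-(1,3-dioxolan-2-yl)phenyl N-(propan-2-yl)carbamate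
Conditions: i-PrNCO, Et3N (cat.), CH2Cl2, rt
Reagents that add atoms: isopropyl isocyanate, CC(C)N=C=O
Why: Base-catalysed addition of the phenol to the isocyanate, which gives the carbamate needed as a removable ortho-directing group.

**Step 14**
Reactants: 21 2-chloro-3-(1,3-dioxolan-2-yl)phenyl N-(propan-2-yl)carbamate
Product: 24 2-chloro-3-(1,3-dioxolan-2-yl)-6-(trimethylsilyl)phenyl N-(propan-2-yl)carbamate, via N-silyl carbamate 22 (not isolated), via ortho-lithiated N-silyl carbamate 23 (not isolated)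
Conditions: TMSOTf, TMEDA, Et2O, 0 °C; then n-BuLi, TMEDA, −78 °C; TMSCl; sat. aq. NH4Cl
Reagents that add atoms: chlorotrimethylsilane, C[Si](C)(C)Cl
Why: Directed ortho-metalation, in which in-situ N-silylation makes the carbamate a strong directing group, n-BuLi/TMEDA lithiates the only free ortho position (the other carries chlorine) and chlorotrimethylsilane traps the anion.

**Step 15**
Reactants: 24 2-chloro-3-(1,3-dioxolan-2-yl)-6-(trimethylsilyl)phenyl N-(propan-2-yl)carbamate
Product: 26 2-chloro-3-(1,3-dioxolan-2-yl)-6-(trimethylsilyl)phenyl trifluoromethanesulfonate, via silylphenol 25 (not isolated)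
Conditions: DBU, Et2NH, MeCN, 40 °C; then PhNTf2, rt
Reagents that add atoms: N-phenylbis(trifluoromethanesulfonimide), O=S(=O)(N(c1ccccc1)S(=O)(=O)C(F)(F)F)C(F)(F)F
Why: E1cB cleavage of the N-monosubstituted carbamate by DBU (the isocyanate is scavenged by diethylamine as a urea) followed by O-triflation of the phenoxide, which gives the ortho-silylaryl triflate aryne precursor.

**Step 16**
Reactants: 18 4-[(2S,3S)-3-[(2R,3R)-3-(3,5-dimethoxyphenyl)-6-methoxy-2-(4-methoxyphenyl)-2,3-dihydro-1-benzofuran-4-yl]oxiran-2-yl]phenyl trifluoromethanesulfonate; 26 2-chloro-3-(1,3-dioxolan-2-yl)-6-(trimethylsilyl)phenyl trifluoromethanesulfonate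
Product: 29 4-[(2R,3R)-4-chloro-3-[(2R,3R)-3-(3,5-dimethoxyphenyl)-6-methoxy-2-(4-methoxyphenyl)-2,3-dihydro-1-benzofuran-4-yl]-5-(1,3-dioxolan-2-yl)-2,3-dihydro-1-benzofuran-2-yl]phenyl trifluoromethanesulfonate, via chloroaryne 27 (not isolated), via oxiranium aryl-anion betaine 28 (not isolated)
Conditions: CsF (6 equiv), 26 (2.5 equiv, slow addition), MeCN–toluene, 40 °C
Reagents that add atoms: none
Why: Proposed new method: fluoride removes the silyl group of 26 and triflate leaves to give aryne 27, the oxirane oxygen of 18 adds to the aryne carbon remote from chlorine to give betaine 28, the benzylic C3–O bond of the oxiranium then heterolyses and the ortho aryl carbanion, held about 3 Å away, collapses onto C3 within the ion pair, so that O1–C7a and C3–C3a form in one operation. The closest known reaction type is the fluoride-triggered formal insertion of arynes into the benzylic C–O bond of monoaryl oxiranes to give 3-aryl-2,3-dihydrobenzofurans, which has not been shown on 2,3-diaryloxiranes or with transfer of configuration. The dihydrofuran ring closes as a formal [3+2] annulation, a ring expansion of the oxirane by the two aryne carbons in which the C–C bond forms by five-membered anion–cation recombination. C2 keeps its configuration because its C–O bond is never broken (the descriptor changes from S to R only through the priority rules), and C3 is set by delivery of the carbanion to the face that oxygen has just left (retention), which is also the thermodynamically preferred trans arrangement to the C2 aryl group. The step needs two regioselectivities: oxygen must bond to the aryne carbon para to the masked formyl group, which the adjacent chlorine secures by inductive stabilisation of the developing ortho carbanion (aryne distortion) reinforced by its bulk, and the oxiranium must open at C3 and not at C2, which the strongly electron-withdrawing triflate on the C2 aryl ring secures by making the C2 benzylic cation the poorer one.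

**Step 17**
Reactants: 29 4-[(2R,3R)-4-chloro-3-[(2R,3R)-3-(3,5-dimethoxyphenyl)-6-methoxy-2-(4-methoxyphenyl)-2,3-dihydro-1-benzofuran-4-yl]-5-(1,3-dioxolan-2-yl)-2,3-dihydro-1-benzofuran-2-yl]phenyl trifluoromethanesulfonate
Product: 30 4-[(2R,3R)-4-chloro-3-[(2R,3R)-3-(3,5-dimethoxyphenyl)-6-methoxy-2-(4-methoxyphenyl)-2,3-dihydro-1-benzofuran-4-yl]-5-(1,3-dioxolan-2-yl)-2,3-dihydro-1-benzofuran-2-yl]phenol
Conditions: Et4NOH (aq.), 1,4-dioxane, rt; then dil. HCl to pH 6
Reagents that add atoms: none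
Why: Hydroxide attack at sulfur (S–O cleavage) removes the aryl triflate once it has served as the cation-destabilising group, and should leave the acetal, the aryl chloride and the methyl ethers untouched.

**Step 18**
Reactants: 30 4-[(2R,3R)-4-chloro-3-[(2R,3R)-3-(3,5-dimethoxyphenyl)-6-methoxy-2-(4-methoxyphenyl)-2,3-dihydro-1-benzofuran-4-yl]-5-(1,3-dioxolan-2-yl)-2,3-dihydro-1-benzofuran-2-yl]phenol
Product: 31 4-[(2R,3R)-3-[(2R,3R)-3-(3,5-dimethoxyphenyl)-6-methoxy-2-(4-methoxyphenyl)-2,3-dihydro-1-benzofuran-4-yl]-5-(1,3-dioxolan-2-yl)-2,3-dihydro-1-benzofuran-2-yl]phenol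
Conditions: Pd(IPr)(allyl)Cl (3 mol%; IPr = 1,3-bis(2,6-diisopropylphenyl)imidazol-2-ylidene), KOt-Bu, i-PrOH, 60 °C
Reagents that add atoms: none
Why: Palladium-catalysed transfer hydrodehalogenation, in which oxidative addition of the hindered aryl chloride to zerovalent palladium, chloride–isopropoxide exchange, β-hydride elimination and C–H reductive elimination remove the directing chlorine under basic conditions that spare the acetal.

**Step 19**
Reactants: 31 4-[(2R,3R)-3-[(2R,3R)-3-(3,5-dimethoxyphenyl)-6-methoxy-2-(4-methoxyphenyl)-2,3-dihydro-1-benzofuran-4-yl]-5-(1,3-dioxolan-2-yl)-2,3-dihydro-1-benzofuran-2-yl]phenol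
Product: 32 (2R,3R)-3-[(2R,3R)-3-(3,5-dihydroxyphenyl)-6-hydroxy-2-(4-hydroxyphenyl)-2,3-dihydro-1-benzofuran-4-yl]-2-(4-hydroxyphenyl)-2,3-dihydro-1-benzofuran-5-carbaldehyde (CNP0318276.1)
Conditions: BBr3 (excess), CH2Cl2, −78 → 0 °C; then H2O–THF
Reagents that add atoms: water, O
Why: Lewis-acid ether cleavage of the four aryl methyl ethers with concomitant opening of the dioxolane, whose hydrolysis on work-up returns the aldehyde; both dihydrobenzofurans are already the thermodynamic trans isomers, so any reversible C2–O ionisation should return the same configuration.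

**Compound list**
1 | 2-bromo-4,6-dimethoxybenzaldehyde | COc1cc(OC)c(C=O)c(Br)c1 | starting material
2 | 2-bromo-6-hydroxy-4-methoxybenzaldehyde | COc1cc(O)c(C=O)c(Br)c1 | intermediate
3 | 4-methoxybenzyl chloride | COc1ccc(CCl)cc1 | starting material
4 | 2-bromo-4-methoxy-6-[(4-methoxyphenyl)methoxy]benzaldehyde | COc1ccc(COc2cc(OC)cc(Br)c2C=O)cc1 | intermediate
5 | 3,5-dimethoxyphenylmagnesium chloride | COc1cc(OC)cc([Mg]Cl)c1 | starting material
6 | {2-bromo-4-methoxy-6-[(4-methoxyphenyl)methoxy]phenyl}(3,5-dimethoxyphenyl)methanol (racemic) | COc1ccc(COc2cc(OC)cc(Br)c2C(O)c2cc(OC)cc(OC)c2)cc1 | intermediate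
7 | {2-bromo-4-methoxy-6-[(4-methoxyphenyl)methoxy]phenyl}(3,5-dimethoxyphenyl)methanone | COc1ccc(COc2cc(OC)cc(Br)c2C(=O)c2cc(OC)cc(OC)c2)cc1 | intermediate
8 | hydrazone of 7 | COc1ccc(COc2cc(OC)cc(Br)c2C(=NN)c2cc(OC)cc(OC)c2)cc1 | intermediate
9 | 1-bromo-2-[diazo(3,5-dimethoxyphenyl)methyl]-5-methoxy-3-[(4-methoxyphenyl)methoxy]benzene | COc1ccc(COc2cc(OC)cc(Br)c2C(=[N+]=[N-])c2cc(OC)cc(OC)c2)cc1 | intermediate
10 | (2S,3R)-4-bromo-3-(3,5-dimethoxyphenyl)-6-methoxy-2-(4-methoxyphenyl)-2,3-dihydro-1-benzofuran (cis) | Brc1cc(OC)cc2c1[C@@H](c1cc(OC)cc(OC)c1)[C@@H](c1ccc(OC)cc1)O2 | intermediate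
11 | (2R,3R)-4-bromo-3-(3,5-dimethoxyphenyl)-6-methoxy-2-(4-methoxyphenyl)-2,3-dihydro-1-benzofuran (trans) | Brc1cc(OC)cc2c1[C@@H](c1cc(OC)cc(OC)c1)[C@H](c1ccc(OC)cc1)O2 | intermediate
12 | [(2R,3R)-3-(3,5-dimethoxyphenyl)-6-methoxy-2-(4-methoxyphenyl)-2,3-dihydro-1-benzofuran-4-yl]lithium | [Li]c1cc(OC)cc2c1[C@@H](c1cc(OC)cc(OC)c1)[C@H](c1ccc(OC)cc1)O2 | intermediate
13 | (2R,3R)-3-(3,5-dimethoxyphenyl)-6-methoxy-2-(4-methoxyphenyl)-2,3-dihydro-1-benzofuran-4-carbaldehyde | O=Cc1cc(OC)cc2c1[C@@H](c1cc(OC)cc(OC)c1)[C@H](c1ccc(OC)cc1)O2 | intermediate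
14 | diethyl [(4-hydroxyphenyl)methyl]phosphonate | CCOP(=O)(Cc1ccc(O)cc1)OCC | starting material
15 | 4-[(diethoxyphosphoryl)methyl]phenyl trifluoromethanesulfonate | CCOP(=O)(Cc1ccc(OS(=O)(=O)C(F)(F)F)cc1)OCC | intermediate
16 | sodium (diethoxyphosphoryl)[4-(trifluoromethanesulfonyloxy)phenyl]methanide | CCOP(=O)([CH-]c1ccc(OS(=O)(=O)C(F)(F)F)cc1)OCC.[Na+] | intermediate
17 | 4-[(E)-2-[(2R,3R)-3-(3,5-dimethoxyphenyl)-6-methoxy-2-(4-methoxyphenyl)-2,3-dihydro-1-benzofuran-4-yl]ethenyl]phenyl trifluoromethanesulfonate | FC(F)(F)S(=O)(=O)Oc1ccc(/C=C/c2cc(OC)cc3c2[C@@H](c2cc(OC)cc(OC)c2)[C@H](c2ccc(OC)cc2)O3)cc1 | intermediate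
18 | 4-[(2S,3S)-3-[(2R,3R)-3-(3,5-dimethoxyphenyl)-6-methoxy-2-(4-methoxyphenyl)-2,3-dihydro-1-benzofuran-4-yl]oxiran-2-yl]phenyl trifluoromethanesulfonate | O1[C@@H](c2cc(OC)cc3c2[C@@H](c2cc(OC)cc(OC)c2)[C@H](c2ccc(OC)cc2)O3)[C@@H]1c1ccc(OS(=O)(=O)C(F)(F)F)cc1 | intermediate
19 | 2-chloro-3-hydroxybenzaldehyde | Oc1cccc(C=O)c1Cl | starting material
20 | 2-chloro-3-(1,3-dioxolan-2-yl)phenol | Oc1cccc(C2OCCO2)c1Cl | intermediate
21 | 2-chloro-3-(1,3-dioxolan-2-yl)phenyl N-(propan-2-yl)carbamate | CC(C)NC(=O)Oc1cccc(C2OCCO2)c1Cl | intermediate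
22 | 2-chloro-3-(1,3-dioxolan-2-yl)phenyl N-(propan-2-yl)-N-(trimethylsilyl)carbamate | CC(C)N([Si](C)(C)C)C(=O)Oc1cccc(C2OCCO2)c1Cl | intermediate
23 | 6-lithio derivative of 22 | CC(C)N([Si](C)(C)C)C(=O)Oc1c([Li])ccc(C2OCCO2)c1Cl | intermediate
24 | 2-chloro-3-(1,3-dioxolan-2-yl)-6-(trimethylsilyl)phenyl N-(propan-2-yl)carbamate | CC(C)NC(=O)Oc1c([Si](C)(C)C)ccc(C2OCCO2)c1Cl | intermediate
25 | 2-chloro-3-(1,3-dioxolan-2-yl)-6-(trimethylsilyl)phenol | Oc1c([Si](C)(C)C)ccc(C2OCCO2)c1Cl | intermediate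
26 | 2-chloro-3-(1,3-dioxolan-2-yl)-6-(trimethylsilyl)phenyl trifluoromethanesulfonate | C[Si](C)(C)c1ccc(C2OCCO2)c(Cl)c1OS(=O)(=O)C(F)(F)F | intermediate
27 | 2-(2-chloro-3,4-didehydrophenyl)-1,3-dioxolane (3-chloro-4-(1,3-dioxolan-2-yl)benzyne) | ClC1=C(C2OCCO2)C=CC#C1 | intermediate
28 | O-aryl oxiranium betaine from 18 and 27 (aryl carbanion ortho to the oxonium oxygen and to chlorine) | Clc1[c-]c([O+]2[C@@H](c3cc(OC)cc4c3[C@@H](c3cc(OC)cc(OC)c3)[C@H](c3ccc(OC)cc3)O4)[C@@H]2c2ccc(OS(=O)(=O)C(F)(F)F)cc2)ccc1C1OCCO1 | intermediate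
29 | 4-[(2R,3R)-4-chloro-3-[(2R,3R)-3-(3,5-dimethoxyphenyl)-6-methoxy-2-(4-methoxyphenyl)-2,3-dihydro-1-benzofuran-4-yl]-5-(1,3-dioxolan-2-yl)-2,3-dihydro-1-benzofuran-2-yl]phenyl trifluoromethanesulfonate | O1CCOC1c1ccc2c(c1Cl)[C@@H](c1cc(OC)cc3c1[C@@H](c1cc(OC)cc(OC)c1)[C@H](c1ccc(OC)cc1)O3)[C@H](c1ccc(OS(=O)(=O)C(F)(F)F)cc1)O2 | intermediate
30 | 4-[(2R,3R)-4-chloro-3-[(2R,3R)-3-(3,5-dimethoxyphenyl)-6-methoxy-2-(4-methoxyphenyl)-2,3-dihydro-1-benzofuran-4-yl]-5-(1,3-dioxolan-2-yl)-2,3-dihydro-1-benzofuran-2-yl]phenol | O1CCOC1c1ccc2c(c1Cl)[C@@H](c1cc(OC)cc3c1[C@@H](c1cc(OC)cc(OC)c1)[C@H](c1ccc(OC)cc1)O3)[C@H](c1ccc(O)cc1)O2 | intermediate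
31 | 4-[(2R,3R)-3-[(2R,3R)-3-(3,5-dimethoxyphenyl)-6-methoxy-2-(4-methoxyphenyl)-2,3-dihydro-1-benzofuran-4-yl]-5-(1,3-dioxolan-2-yl)-2,3-dihydro-1-benzofuran-2-yl]phenol | O1CCOC1c1ccc2c(c1)[C@@H](c1cc(OC)cc3c1[C@@H](c1cc(OC)cc(OC)c1)[C@H](c1ccc(OC)cc1)O3)[C@H](c1ccc(O)cc1)O2 | intermediate
32 | (2R,3R)-3-[(2R,3R)-3-(3,5-dihydroxyphenyl)-6-hydroxy-2-(4-hydroxyphenyl)-2,3-dihydro-1-benzofuran-4-yl]-2-(4-hydroxyphenyl)-2,3-dihydro-1-benzofuran-5-carbaldehyde | O=Cc1ccc2c(c1)[C@@H](c1cc(O)cc3c1[C@@H](c1cc(O)cc(O)c1)[C@H](c1ccc(O)cc1)O3)[C@H](c1ccc(O)cc1)O2 | target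

**Step count**
Total: 19 steps. Longest linear sequence: 14 steps (steps 1–8, 10, 11, 16–19); the phosphonate (step 9) and the aryne precursor (steps 12–15) are side branches.

**Steps most likely to fail**

1. Step 16 (proposed new method). Possible failures are:
   - opening of the oxiranium at C2 instead of C3;
   - bonding of oxygen to the wrong aryne carbon;
   - protonation of the aryl carbanion by acetonitrile, β-proton abstraction or a Meinwald-type hydride shift before the C–C bond forms;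
   - capture of the C3 cation by the neighbouring 3,5-dimethoxyphenyl ring in a six-membered Friedel–Crafts closure;
   - loss of trans selectivity through bond rotation in the ion pair.

   The fallback uses known chemistry, a second donor/donor carbene C–H insertion that forms the C2–C3 bond instead. It sets out from aldehyde 13 and comes back to the route at target 32. Commercial 3-bromo-4-hydroxybenzaldehyde is alkylated with 3 (K2CO3, DMF) to 3-bromo-4-[(4-methoxyphenyl)methoxy]benzaldehyde F1 and acetalised (ethylene glycol, TsOH) to 2-{3-bromo-4-[(4-methoxyphenyl)methoxy]phenyl}-1,3-dioxolane F2. Bromine–lithium exchange (n-BuLi, THF, −78 °C) gives the aryllithium F3, which adds to 13 to give the diaryl carbinol F4. Dess–Martin oxidation gives the ketone F5, hydrazine the hydrazone F6, and MnO2 the diaryldiazomethane F7. Rh2(R-PTAD)4 (or its antipode, chosen for the 3R centre) should convert F7 into the cis-dihydrobenzofuran F8 by insertion into the 4-methoxybenzylic C–H bond. BF3·OEt2 epimerises C2 to the trans-dihydrobenzofuran F9, the penta-O-methyl dioxolane of the target, which goes to 32 under the conditions of step 19.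

2. Step 19. Possible failures are acid-induced opening of the dihydrobenzofurans to benzylic cations or quinone methides followed by Friedel–Crafts cyclisation or oligomerisation, and conversion of the aldehyde into a benzal bromide that does not hydrolyse cleanly. The fallback sets out from 31 and comes back at 32. Nucleophilic SN2 demethylation with NaSEt (DMF, 130 °C), under which the dioxolane stays in place and shields the aldehyde, should give the pentaphenol acetal F10. Dilute aqueous HCl in THF at rt then releases the aldehyde to give 32.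

3. Step 5. The condensation may stall because the carbonyl group is shielded by the two ortho substituents, and forcing conditions may lead to azine formation or ether cleavage. The fallback sets out from ketone 7 and comes back at the diazo compound 9, which is passed to the rhodium catalyst as in step 6. 1,2-Bis(tert-butyldimethylsilyl)hydrazine with catalytic Sc(OTf)3, a condensation much less sensitive to hindrance, gives the N-silyl hydrazone F11. Oxidation with (difluoroiodo)benzene and 2-chloropyridine in CH2Cl2 then gives 9 directly.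

**Further compounds**
F1 | step 16 | 3-bromo-4-[(4-methoxyphenyl)methoxy]benzaldehyde | COc1ccc(COc2ccc(C=O)cc2Br)cc1
F2 | step 16 | 2-{3-bromo-4-[(4-methoxyphenyl)methoxy]phenyl}-1,3-dioxolane | COc1ccc(COc2ccc(C3OCCO3)cc2Br)cc1
F3 | step 16 | {5-(1,3-dioxolan-2-yl)-2-[(4-methoxyphenyl)methoxy]phenyl}lithium | COc1ccc(COc2ccc(C3OCCO3)cc2[Li])cc1
F4 | step 16 | {5-(1,3-dioxolan-2-yl)-2-[(4-methoxyphenyl)methoxy]phenyl}[(2R,3R)-3-(3,5-dimethoxyphenyl)-6-methoxy-2-(4-methoxyphenyl)-2,3-dihydro-1-benzofuran-4-yl]methanol (carbinol epimers) | COc1ccc(COc2ccc(C3OCCO3)cc2C(O)c2cc(OC)cc3c2[C@@H](c2cc(OC)cc(OC)c2)[C@H](c2ccc(OC)cc2)O3)cc1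
F5 | step 16 | {5-(1,3-dioxolan-2-yl)-2-[(4-methoxyphenyl)methoxy]phenyl}[(2R,3R)-3-(3,5-dimethoxyphenyl)-6-methoxy-2-(4-methoxyphenyl)-2,3-dihydro-1-benzofuran-4-yl]methanone | COc1ccc(COc2ccc(C3OCCO3)cc2C(=O)c2cc(OC)cc3c2[C@@H](c2cc(OC)cc(OC)c2)[C@H](c2ccc(OC)cc2)O3)cc1
F6 | step 16 | hydrazone of F5 | COc1ccc(COc2ccc(C3OCCO3)cc2C(=NN)c2cc(OC)cc3c2[C@@H](c2cc(OC)cc(OC)c2)[C@H](c2ccc(OC)cc2)O3)cc1
F7 | step 16 | diaryldiazomethane from F6 | COc1ccc(COc2ccc(C3OCCO3)cc2C(=[N+]=[N-])c2cc(OC)cc3c2[C@@H](c2cc(OC)cc(OC)c2)[C@H](c2ccc(OC)cc2)O3)cc1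
F8 | step 16 | 2-[(2S,3R)-3-[(2R,3R)-3-(3,5-dimethoxyphenyl)-6-methoxy-2-(4-methoxyphenyl)-2,3-dihydro-1-benzofuran-4-yl]-2-(4-methoxyphenyl)-2,3-dihydro-1-benzofuran-5-yl]-1,3-dioxolane (cis) | O1CCOC1c1ccc2c(c1)[C@@H](c1cc(OC)cc3c1[C@@H](c1cc(OC)cc(OC)c1)[C@H](c1ccc(OC)cc1)O3)[C@@H](c1ccc(OC)cc1)O2
F9 | step 16 | 2-[(2R,3R)-3-[(2R,3R)-3-(3,5-dimethoxyphenyl)-6-methoxy-2-(4-methoxyphenyl)-2,3-dihydro-1-benzofuran-4-yl]-2-(4-methoxyphenyl)-2,3-dihydro-1-benzofuran-5-yl]-1,3-dioxolane (trans) | O1CCOC1c1ccc2c(c1)[C@@H](c1cc(OC)cc3c1[C@@H](c1cc(OC)cc(OC)c1)[C@H](c1ccc(OC)cc1)O3)[C@H](c1ccc(OC)cc1)O2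
F10 | step 19 | 5-[(2R,3R)-4-[(2R,3R)-5-(1,3-dioxolan-2-yl)-2-(4-hydroxyphenyl)-2,3-dihydro-1-benzofuran-3-yl]-6-hydroxy-2-(4-hydroxyphenyl)-2,3-dihydro-1-benzofuran-3-yl]benzene-1,3-diol | O1CCOC1c1ccc2c(c1)[C@@H](c1cc(O)cc3c1[C@@H](c1cc(O)cc(O)c1)[C@H](c1ccc(O)cc1)O3)[C@H](c1ccc(O)cc1)O2
F11 | step 5 | N-(tert-butyldimethylsilyl)hydrazone of 7 | COc1ccc(COc2cc(OC)cc(Br)c2C(=NN[Si](C)(C)C(C)(C)C)c2cc(OC)cc(OC)c2)cc1
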